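**Retrosynthetic overview**

1. The C50 skeleton is cut once, at the C8–C9 single bond between two sp2 carbons: C16 acyclic end (C1–C8, iodide 14) plus C34 ring half (C9–C6′, enyne 40). The bond is made by a palladium/formate reductive syn-hydroalkenylation in which the (E)-C8 iodide adds across a C9≡C10 triple bond; both partners are electrophilic π-components (like polarity) and formate is the reductant.
2. Enabling feature: C9 carries the chain methyl of the trisubstituted (E)-C9=C10 alkene and sits between C8H= and the C11=C12 to C7′=C8′ heptaene. C9=C10 can therefore be stored as a methyl-capped alkyne CH3–C9≡C10, whose two carbons are told apart by methyl against polyenyl.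
3. Enyne 40: Julia–Kocienski olefination at C7′=C8′ of ring sulfone 30 with C19 ynal 39; 39 comes from the C10 dialdehyde by two Horner–Wadsworth–Emmons (HWE) reactions (C11=C12 with a but-2-ynyl phosphonate, C11′=C12′ with a C5 phosphonate ester).
4. The one carbocycle (cyclohexene C1′–C6′) is not formed in the route; it is carried from 2,4,4-trimethylcyclohex-2-enone. C2′ is set by rhodium-catalysed conjugate vinylation of the derived 2,5-dienone, C6′ by CBS reduction at C4′ and suprafacial [2,3]-Wittig–Still transfer of CH2OH; the vinyl group becomes the (E)-hydroxyprenyl side chain.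
5. Iodide 14: Evans deconjugative α-prenylation of an N-senecioyl oxazolidinone (C2), Mukaiyama hydration of the isopropenyl group (C1 carbinol), HWE extension by C5, Takai iodo-olefination (C7=C8).

Key step: step 26

Remark: carotenoid numbering is used (acyclic end C1–C15 with methyls on C5, C9, C13; ring half C15′–C7′, ring C1′–C6′, ring side chain C1″–C4″), and compounds 15, 33 and 35 are taken to be catalogue compounds.

**C16 fragment (steps 1–9)**

Step 1
Reactants: 1 (S)-4-benzyloxazolidin-2-one; 2 3-methylbut-2-enoyl chloride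
Product: 3 (S)-4-benzyl-3-(3-methylbut-2-enoyl)oxazolidin-2-one
Conditions: n-BuLi, THF, −78 °C to 0 °C
Reagents that add atoms: none
Why: N-acylation of the lithiated oxazolidinone by the acid chloride is the routine attachment of an Evans auxiliary.

Step 2
Reactants: 3 N-senecioyl oxazolidinone; 4 1-bromo-3-methylbut-2-ene
Product: 5 (S)-4-benzyl-3-[(2S)-5-methyl-2-(prop-1-en-2-yl)hex-4-enoyl]oxazolidin-2-one
Conditions: NaN(SiMe3)2, THF, −78 °C to −30 °C
Reagents that add atoms: none
Why: γ-deprotonation gives the chelated (Z)-sodium dienolate, which should be alkylated at the α-carbon on the face opposite the benzyl group (Evans deconjugative alkylation), setting C2 (S in the imide, R in the target).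

Step 3
Reactants: 5 α-prenylated imide
Product: 6 (S)-4-benzyl-3-[(2S)-2-(2-hydroxypropan-2-yl)-5-methylhex-4-enoyl]oxazolidin-2-one
Conditions: Co(acac)2 (20 mol %), PhSiH3, O2 (1 atm), THF/i-PrOH, 0 °C to rt
Reagents that add atoms: dioxygen, O=O
Why: Mukaiyama hydration (hydrogen-atom transfer, Markovnikov) should convert the 1,1-disubstituted isopropenyl alkene into the tertiary C1 carbinol faster than the trisubstituted prenyl alkene, as in the hydration of limonene to α-terpineol.

Step 4
Reactants: 6 hydroxy imide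
Product: 7 (S)-4-benzyl-3-[(2S)-5-methyl-2-{2-[(triethylsilyl)oxy]propan-2-yl}hex-4-enoyl]oxazolidin-2-one
Conditions: Et3SiOTf, 2,6-lutidine, CH2Cl2, −78 °C to 0 °C
Reagents that add atoms: triethylsilyl trifluoromethanesulfonate, CC[Si](CC)(CC)OS(=O)(=O)C(F)(F)F
Why: silylation of the tertiary alcohol with the silyl triflate blocks retro-aldol cleavage and β-elimination in the aldehyde steps that follow.

Step 5
Reactants: 7 silyl ether imide
Product: 8 (2R)-5-methyl-2-{2-[(triethylsilyl)oxy]propan-2-yl}hex-4-en-1-ol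
Conditions: LiBH4, MeOH (1 equiv), Et2O, 0 °C
Reagents that add atoms: none
Why: reductive cleavage of the N-acyl oxazolidinone gives the primary alcohol and returns the auxiliary without touching the α-stereocentre.

Step 6
Reactants: 8 primary alcohol
Product: 9 (2S)-5-methyl-2-{2-[(triethylsilyl)oxy]propan-2-yl}hex-4-enal
Conditions: Dess–Martin periodinane, NaHCO3, CH2Cl2, 0 °C
Reagents that add atoms: none
Why: buffered Dess–Martin oxidation should give the α-branched aldehyde without epimerisation; it is used at once.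

Step 7
Reactants: 9 aldehyde; 10 diethyl (3-cyano-2-methylprop-2-en-1-yl)phosphonate
Product: 11 (2E,4E,6R)-3,9-dimethyl-6-{2-[(triethylsilyl)oxy]propan-2-yl}deca-2,4,8-trienenitrile
Conditions: LiN(SiMe3)2, THF, −78 °C to 0 °C
Reagents that add atoms: none
Why: Horner–Wadsworth–Emmons olefination with the allylic phosphonate anion should form C3=C4 with E selectivity and bring in C5–C7; a minor (2Z) isomer would be removed by chromatography.

Step 8
Reactants: 11 dienenitrile
Product: 12 (2E,4E,6R)-3,9-dimethyl-6-{2-[(triethylsilyl)oxy]propan-2-yl}deca-2,4,8-trienal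
Conditions: i-Bu2AlH, CH2Cl2, −78 °C; aqueous tartaric acid work-up
Reagents that add atoms: water, O
Why: half-reduction of the nitrile to the aluminium aldiminate and hydrolysis gives the dienal (C7 aldehyde) without touching the silyl ether or the alkene geometry.

Step 9
Reactants: 12 dienal; 13 iodoform
Product: 14 triethyl{[(3R,4E,6E,8E)-9-iodo-2,6-dimethyl-3-(3-methylbut-2-en-1-yl)nona-4,6,8-trien-2-yl]oxy}silane
Conditions: CrCl2, THF/1,4-dioxane, 0 °C to rt, dark
Reagents that add atoms: none
Why: Takai iodo-olefination (geminal dichromium carbenoid from CHI3 and CrCl2) should convert the enal into the (E)-alkenyl iodide, adding C8 and setting C7=C8.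

**Ring sulfone (steps 10–18)**

Step 10
Reactants: 15 2,4,4-trimethylcyclohex-2-en-1-one
Product: 16 2,4,4-trimethylcyclohexa-2,5-dien-1-one
Conditions: DDQ, 1,4-dioxane, reflux
Reagents that add atoms: none
Why: DDQ dehydrogenation of the α′,β′-positions gives the cross-conjugated dienone, as in the steroid 4-en-3-one to 1,4-dien-3-one oxidation; the quaternary carbon prevents aromatisation.

Step 11
Reactants: 16 dienone; 17 potassium ethenyltrifluoroborate
Product: 18 (5S)-5-ethenyl-2,4,4-trimethylcyclohex-2-en-1-one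
Conditions: [Rh(cod)2]BF4 (3 mol %), (S)-BINAP (3.3 mol %), toluene/H2O, 100 °C
Reagents that add atoms: none
Why: Hayashi–Miyaura rhodium-catalysed asymmetric 1,4-addition should deliver the vinyl group to the α-unsubstituted enone arm rather than the α-methyl one, on the face selected by (S)-BINAP (assigned by analogy with the cyclohexenone model), which sets C2′.

Step 12
Reactants: 18 vinyl enone
Product: 19 (1R,5S)-5-ethenyl-2,4,4-trimethylcyclohex-2-en-1-ol
Conditions: (S)-Me-CBS oxazaborolidine (20 mol %), catecholborane, toluene, −78 °C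
Reagents that add atoms: none
Why: Corey–Bakshi–Shibata reduction treats the α-methyl alkenyl arm as the large group and should give the (1R) allylic alcohol, trans to the vinyl group, under catalyst control; catecholborane does not hydroborate the vinyl group at this temperature.

Step 13
Reactants: 19 allylic alcohol; 20 tributyl(iodomethyl)stannane
Product: 21 tributyl({[(1R,5S)-5-ethenyl-2,4,4-trimethylcyclohex-2-en-1-yl]oxy}methyl)stannane
Conditions: KH, THF, 0 °C to rt
Reagents that add atoms: none
Why: Williamson etherification of the potassium alkoxide with the iodomethylstannane gives the stannylmethyl ether needed for the Wittig–Still rearrangement.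

Step 14
Reactants: 21 stannylmethyl ether
Product: 23 [(1R,5S)-5-ethenyl-2,6,6-trimethylcyclohex-2-en-1-yl]methanol, via lithiomethyl ether 22 (not isolated)
Conditions: n-BuLi, THF, −78 °C to −40 °C
Reagents that add atoms: none
Why: tin–lithium exchange gives the α-alkoxymethyllithium, which should undergo the [2,3]-Wittig–Still rearrangement through a five-membered envelope transition state, moving CH2OH suprafacially from O–C4′ to C6′ (so C6′ is set by C4′, trans to the C2′ substituent) and the double bond to C4′=C5′.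

Step 15
Reactants: 23 primary alcohol
Product: 24 5-({[(1R,5S)-5-ethenyl-2,6,6-trimethylcyclohex-2-en-1-yl]methyl}sulfanyl)-1-phenyl-1H-tetrazole
Conditions: 1-phenyl-1H-tetrazole-5-thiol, PPh3, DIAD, THF, 0 °C to rt
Reagents that add atoms: 1-phenyl-1H-tetrazole-5-thiol, Sc1nnnn1-c1ccccc1
Why: Mitsunobu thioetherification of the primary alcohol with the acidic tetrazolethiol installs the Julia–Kocienski handle at C7′.

Step 16
Reactants: 24 sulfide
Product: 26 2-[(1S,5R)-4,6,6-trimethyl-5-{[(1-phenyl-1H-tetrazol-5-yl)sulfanyl]methyl}cyclohex-3-en-1-yl]ethan-1-ol, via B-alkyl-9-BBN adduct 25 (not isolated)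
Conditions: 9-BBN, THF, 0 °C to rt; then NaOH, H2O2, 0 °C
Reagents that add atoms: hydrogen peroxide, OO
Why: 9-BBN should hydroborate the monosubstituted vinyl group anti-Markovnikov and leave the trisubstituted ring alkene; oxidation of the C–B bond gives the primary alcohol (C2″).

Step 17
Reactants: 26 sulfide alcohol
Product: 27 2-[(1S,5R)-4,6,6-trimethyl-5-{[(1-phenyl-1H-tetrazol-5-yl)sulfonyl]methyl}cyclohex-3-en-1-yl]ethan-1-ol
Conditions: (NH4)6Mo7O24·4H2O (10 mol %), H2O2, EtOH, 0 °C to rt
Reagents that add atoms: hydrogen peroxide, OO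
Why: molybdate-catalysed peroxide oxidation takes the sulfide to the sulfone without epoxidising the trisubstituted alkene or oxidising the alcohol.

Step 18
Reactants: 27 sulfone alcohol; 28 ethyl 2-(triphenyl-λ5-phosphanylidene)propanoate
Product: 30 ethyl (2E)-2-methyl-4-[(1S,5R)-4,6,6-trimethyl-5-{[(1-phenyl-1H-tetrazol-5-yl)sulfonyl]methyl}cyclohex-3-en-1-yl]but-2-enoate, via aldehyde 29 (not isolated)
Conditions: Dess–Martin periodinane, CH2Cl2, rt; then 28, 40 °C
Reagents that add atoms: none
Why: oxidation to the aldehyde and Wittig reaction with the stabilised α-methyl ylide in the same flask should give the (E)-trisubstituted enoate (C2″=C3″) of the side chain.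

**C19 ynal (steps 19–24)**

Step 19
Reactants: 31 1-bromobut-2-yne
Product: 32 diethyl but-2-yn-1-ylphosphonate
Conditions: P(OEt)3, 120 °C
Reagents that add atoms: triethyl phosphite, CCOP(OCC)OCC
Why: Michaelis–Arbuzov reaction of the primary propargylic bromide gives the phosphonate.

Step 20
Reactants: 32 butynyl phosphonate; 33 (2E,4E,6E)-2,7-dimethylocta-2,4,6-trienedial
Product: 34 (2E,4E,6E,8E)-2,7-dimethyldodeca-2,4,6,8-tetraen-10-ynal
Conditions: LiN(SiMe3)2, THF, −78 °C to 0 °C, 33 in excess (3 equiv)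
Reagents that add atoms: none
Why: HWE reaction of the propargylic phosphonate anion with one formyl group of the symmetrical dialdehyde (excess dialdehyde suppresses double olefination) should give the (E)-enyne C11=C12–C10≡C9–CH3.

Step 21
Reactants: 35 ethyl (2E)-4-bromo-2-methylbut-2-enoate
Product: 36 ethyl (2E)-4-(diethoxyphosphoryl)-2-methylbut-2-enoate
Conditions: P(OEt)3, 120 °C
Reagents that add atoms: triethyl phosphite, CCOP(OCC)OCC
Why: Michaelis–Arbuzov reaction of the allylic bromide gives the C5 phosphonate ester used for crocetin-type chain extension.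

Step 22
Reactants: 34 C14 ynal; 36 C5 phosphonate ester
Product: 37 ethyl (2E,4E,6E,8E,10E,12E)-2,6,11-trimethylhexadeca-2,4,6,8,10,12-hexaen-14-ynoate
Conditions: LiN(SiMe3)2, THF, −78 °C to 0 °C
Reagents that add atoms: none
Why: HWE olefination through the phosphorus-bearing carbon of the vinylogous phosphonate anion should form C11′=C12′ with E selectivity and add C8′–C11′.

Step 23
Reactants: 37 C19 ester
Product: 38 (2E,4E,6E,8E,10E,12E)-2,6,11-trimethylhexadeca-2,4,6,8,10,12-hexaen-14-yn-1-ol
Conditions: i-Bu2AlH, CH2Cl2, −78 °C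
Reagents that add atoms: none
Why: 1,2-reduction of the conjugated ester to the allylic alcohol is routine for polyene esters and leaves the alkyne untouched.

Step 24
Reactants: 38 C19 alcohol
Product: 39 (2E,4E,6E,8E,10E,12E)-2,6,11-trimethylhexadeca-2,4,6,8,10,12-hexaen-14-ynal
Conditions: MnO2, CH2Cl2, rt
Reagents that add atoms: none
Why: MnO2 oxidises the allylic alcohol selectively to the polyenal (C8′ aldehyde).

**Assembly and end game (steps 25–28)**

Step 25
Reactants: 30 ring sulfone; 39 C19 ynal
Product: 40 ethyl (2E)-2-methyl-4-{(1S,5R)-4,6,6-trimethyl-5-[(1E,3E,5E,7E,9E,11E,13E)-3,7,12-trimethylheptadeca-1,3,5,7,9,11,13-heptaen-15-yn-1-yl]cyclohex-3-en-1-yl}but-2-enoate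
Conditions: KN(SiMe3)2, DME, −60 °C to rt, base added to the mixture of 30 and 39
Reagents that add atoms: none
Why: Julia–Kocienski olefination (addition, Smiles rearrangement, loss of SO2 and tetrazololate) should form C7′=C8′ with E selectivity, and the sulfone carbanion at C7′ avoids an epimerisable aldehyde at C6′.

Step 26
Reactants: 14 C16 (E)-trienyl iodide; 40 C34 enyne ester
Product: 41 protected C50 carotenoid (target with C1–OH as triethylsilyl ether and C4″ as ethyl ester)
Conditions: Pd(OAc)2(PPh3)2 (5 mol %), HCO2H (slow addition), Et3N, DMF, 40 °C, dark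
Reagents that add atoms: none
Why: Proposed new method: oxidative addition of zerovalent palladium into the C8–I bond of 14 gives an (E)-trienylpalladium iodide, which adds syn across the C9≡C10 triple bond of 40 with the new C8–C9 bond at the methyl-bearing carbon and palladium at C10, where the adjacent C11=C12 π-system stabilises it; exchange of iodide for formate, loss of CO2 and C–H reductive elimination then put H on C10 cis to C8 and return zerovalent palladium. The closest known reaction type is the palladium-catalysed, formate-mediated hydroarylation and hydrovinylation of internal alkynes (a reductive Heck reaction of an alkyne), which has not been shown on a conjugated polyenyne. No ring is closed and no stereocentre is formed; the only new stereo-element, the (9E) geometry, is fixed by the syn carbopalladation together with retention in the C–H reductive elimination, and the (7E) geometry is carried over from 14. The step needs regioselectivity (C–C bond at C9, not C10), which the small methyl group on C9 against the bulky, conjugating polyenyl group on C10 should secure, as in the carbopalladation of alkyl/aryl and alkyl/alkenyl alkynes. It also needs chemoselectivity for the alkyne over the di- and trisubstituted alkenes, which do not insert into alkenylpalladium species at 40 °C, and for carbopalladation over direct formate reduction of the alkenylpalladium iodide, which slow addition of formic acid should favour. Both partners are electrophilic π-components, so the union is a reductive like-polarity coupling and neither fragment has to be made as an organometallic.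

Step 27
Reactants: 41 protected C50 carotenoid
Product: 42 C1-O-triethylsilyl ether of the target (C4″ now CH2OH)
Conditions: i-Bu2AlH, CH2Cl2, −78 °C
Reagents that add atoms: none
Why: 1,2-reduction of the enoate to the (E)-allylic alcohol is standard for carotenoid esters and leaves the polyene and the silyl ether intact.

Step 28
Reactants: 42 silyl ether
Product: 43 CNP0409952.2 (target)
Conditions: Bu4NF, THF, 0 °C to rt, dark
Reagents that add atoms: none
Why: fluoride cleaves the tertiary triethylsilyl ether to free the C1 carbinol and give the target.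

**Compound list**

1 | (S)-4-benzyloxazolidin-2-one | O=C1N[C@@H](Cc2ccccc2)CO1 | starting material
2 | 3-methylbut-2-enoyl chloride | CC(C)=CC(Cl)=O | starting material
3 | (S)-4-benzyl-3-(3-methylbut-2-enoyl)oxazolidin-2-one | CC(C)=CC(=O)N1[C@@H](Cc2ccccc2)COC1=O | intermediate
4 | 1-bromo-3-methylbut-2-ene | CC(C)=CCBr | starting material
5 | (S)-4-benzyl-3-[(2S)-5-methyl-2-(prop-1-en-2-yl)hex-4-enoyl]oxazolidin-2-one | CC(C)=CC[C@H](C(=O)N1[C@@H](Cc2ccccc2)COC1=O)C(C)=C | intermediate
6 | (S)-4-benzyl-3-[(2S)-2-(2-hydroxypropan-2-yl)-5-methylhex-4-enoyl]oxazolidin-2-one | CC(C)=CC[C@H](C(=O)N1[C@@H](Cc2ccccc2)COC1=O)C(C)(C)O | intermediate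
7 | (S)-4-benzyl-3-[(2S)-5-methyl-2-{2-[(triethylsilyl)oxy]propan-2-yl}hex-4-enoyl]oxazolidin-2-one | CC(C)=CC[C@H](C(=O)N1[C@@H](Cc2ccccc2)COC1=O)C(C)(C)O[Si](CC)(CC)CC | intermediate
8 | (2R)-5-methyl-2-{2-[(triethylsilyl)oxy]propan-2-yl}hex-4-en-1-ol | CC(C)=CC[C@H](CO)C(C)(C)O[Si](CC)(CC)CC | intermediate
9 | (2S)-5-methyl-2-{2-[(triethylsilyl)oxy]propan-2-yl}hex-4-enal | CC(C)=CC[C@H](C=O)C(C)(C)O[Si](CC)(CC)CC | intermediate
10 | diethyl (3-cyano-2-methylprop-2-en-1-yl)phosphonate (E/Z mixture as supplied) | CCOP(=O)(CC(C)=CC#N)OCC | starting material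
11 | (2E,4E,6R)-3,9-dimethyl-6-{2-[(triethylsilyl)oxy]propan-2-yl}deca-2,4,8-trienenitrile | CC(C)=CC[C@H](/C=C/C(C)=C/C#N)C(C)(C)O[Si](CC)(CC)CC | intermediate
12 | (2E,4E,6R)-3,9-dimethyl-6-{2-[(triethylsilyl)oxy]propan-2-yl}deca-2,4,8-trienal | CC(C)=CC[C@H](/C=C/C(C)=C/C=O)C(C)(C)O[Si](CC)(CC)CC | intermediate
13 | iodoform | IC(I)I | starting material
14 | triethyl{[(3R,4E,6E,8E)-9-iodo-2,6-dimethyl-3-(3-methylbut-2-en-1-yl)nona-4,6,8-trien-2-yl]oxy}silane (C16 iodide, C1–C8) | CC(C)=CC[C@H](/C=C/C(C)=C/C=C/I)C(C)(C)O[Si](CC)(CC)CC | intermediate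
15 | 2,4,4-trimethylcyclohex-2-en-1-one | CC1=CC(C)(C)CCC1=O | starting material
16 | 2,4,4-trimethylcyclohexa-2,5-dien-1-one | CC1=CC(C)(C)C=CC1=O | intermediate
17 | potassium ethenyltrifluoroborate | [K+].F[B-](F)(F)C=C | starting material
18 | (5S)-5-ethenyl-2,4,4-trimethylcyclohex-2-en-1-one | C1=C(C)C(=O)C[C@@H](C=C)C1(C)C | intermediate
19 | (1R,5S)-5-ethenyl-2,4,4-trimethylcyclohex-2-en-1-ol (OH trans to vinyl) | C1=C(C)[C@H](O)C[C@@H](C=C)C1(C)C | intermediate
20 | tributyl(iodomethyl)stannane | CCCC[Sn](CCCC)(CCCC)CI | starting material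
21 | tributyl({[(1R,5S)-5-ethenyl-2,4,4-trimethylcyclohex-2-en-1-yl]oxy}methyl)stannane | C1=C(C)[C@H](OC[Sn](CCCC)(CCCC)CCCC)C[C@@H](C=C)C1(C)C | intermediate
22 | ({[(1R,5S)-5-ethenyl-2,4,4-trimethylcyclohex-2-en-1-yl]oxy}methyl)lithium | C1=C(C)[C@H](OC[Li])C[C@@H](C=C)C1(C)C | intermediate (not isolated)
23 | [(1R,5S)-5-ethenyl-2,6,6-trimethylcyclohex-2-en-1-yl]methanol (CH2OH trans to vinyl) | OC[C@@H]1C(C)=CC[C@@H](C=C)C1(C)C | intermediate
24 | 5-({[(1R,5S)-5-ethenyl-2,6,6-trimethylcyclohex-2-en-1-yl]methyl}sulfanyl)-1-phenyl-1H-tetrazole | c1ccc(cc1)-n1nnnc1SC[C@@H]2C(C)=CC[C@@H](C=C)C2(C)C | intermediate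
25 | B-alkyl-9-borabicyclo[3.3.1]nonane adduct of 24 (boron on the terminal carbon of the former vinyl group) | c1ccc(cc1)-n1nnnc1SC[C@@H]2C(C)=CC[C@@H](CCB3C4CCCC3CCC4)C2(C)C | intermediate (not isolated)
26 | 2-[(1S,5R)-4,6,6-trimethyl-5-{[(1-phenyl-1H-tetrazol-5-yl)sulfanyl]methyl}cyclohex-3-en-1-yl]ethan-1-ol | c1ccc(cc1)-n1nnnc1SC[C@@H]2C(C)=CC[C@@H](CCO)C2(C)C | intermediate
27 | 2-[(1S,5R)-4,6,6-trimethyl-5-{[(1-phenyl-1H-tetrazol-5-yl)sulfonyl]methyl}cyclohex-3-en-1-yl]ethan-1-ol | O=S(=O)(C[C@@H]1C(C)=CC[C@@H](CCO)C1(C)C)c1nnnn1-c1ccccc1 | intermediate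
28 | ethyl 2-(triphenyl-λ5-phosphanylidene)propanoate | CCOC(=O)C(C)=P(c1ccccc1)(c1ccccc1)c1ccccc1 | starting material
29 | 2-[(1S,5R)-4,6,6-trimethyl-5-{[(1-phenyl-1H-tetrazol-5-yl)sulfonyl]methyl}cyclohex-3-en-1-yl]acetaldehyde | O=S(=O)(C[C@@H]1C(C)=CC[C@@H](CC=O)C1(C)C)c1nnnn1-c1ccccc1 | intermediate (not isolated)
30 | ethyl (2E)-2-methyl-4-[(1S,5R)-4,6,6-trimethyl-5-{[(1-phenyl-1H-tetrazol-5-yl)sulfonyl]methyl}cyclohex-3-en-1-yl]but-2-enoate (ring sulfone) | O=S(=O)(C[C@@H]1C(C)=CC[C@@H](C/C=C(\C)C(=O)OCC)C1(C)C)c1nnnn1-c1ccccc1 | intermediate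
31 | 1-bromobut-2-yne | CC#CCBr | starting material
32 | diethyl but-2-yn-1-ylphosphonate | CC#CCP(=O)(OCC)OCC | intermediate
33 | (2E,4E,6E)-2,7-dimethylocta-2,4,6-trienedial (C10 dialdehyde) | O=C/C(C)=C/C=C/C=C(C)/C=O | starting material
34 | (2E,4E,6E,8E)-2,7-dimethyldodeca-2,4,6,8-tetraen-10-ynal | CC#C/C=C/C(C)=C/C=C/C=C(C)/C=O | intermediate
35 | ethyl (2E)-4-bromo-2-methylbut-2-enoate | CCOC(=O)/C(C)=C/CBr | starting material
36 | ethyl (2E)-4-(diethoxyphosphoryl)-2-methylbut-2-enoate | CCOC(=O)/C(C)=C/CP(=O)(OCC)OCC | intermediate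
37 | ethyl (2E,4E,6E,8E,10E,12E)-2,6,11-trimethylhexadeca-2,4,6,8,10,12-hexaen-14-ynoate | CC#C/C=C/C(C)=C/C=C/C=C(C)/C=C/C=C(C)/C(=O)OCC | intermediate
38 | (2E,4E,6E,8E,10E,12E)-2,6,11-trimethylhexadeca-2,4,6,8,10,12-hexaen-14-yn-1-ol | CC#C/C=C/C(C)=C/C=C/C=C(C)/C=C/C=C(C)/CO | intermediate
39 | (2E,4E,6E,8E,10E,12E)-2,6,11-trimethylhexadeca-2,4,6,8,10,12-hexaen-14-ynal (C19 ynal) | CC#C/C=C/C(C)=C/C=C/C=C(C)/C=C/C=C(C)/C=O | intermediate
40 | ethyl (2E)-2-methyl-4-{(1S,5R)-4,6,6-trimethyl-5-[(1E,3E,5E,7E,9E,11E,13E)-3,7,12-trimethylheptadeca-1,3,5,7,9,11,13-heptaen-15-yn-1-yl]cyclohex-3-en-1-yl}but-2-enoate (C34 enyne, C9–C6′) | CC#C/C=C/C(C)=C/C=C/C=C(C)/C=C/C=C(C)/C=C/[C@@H]1C(C)=CC[C@@H](C/C=C(\C)C(=O)OCC)C1(C)C | intermediate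
41 | protected C50 carotenoid: all-E (2R,2′S,6′R) target skeleton with C1–OH as triethylsilyl ether and C4″ as ethyl ester | CC(C)=CC[C@H](/C=C/C(C)=C/C=C/C(C)=C/C=C/C(C)=C/C=C/C=C(C)/C=C/C=C(C)/C=C/[C@@H]1C(C)=CC[C@@H](C/C=C(\C)C(=O)OCC)C1(C)C)C(C)(C)O[Si](CC)(CC)CC | intermediate
42 | C1-O-triethylsilyl ether of the target (C4″ alcohol free) | CC(C)=CC[C@H](/C=C/C(C)=C/C=C/C(C)=C/C=C/C(C)=C/C=C/C=C(C)/C=C/C=C(C)/C=C/[C@@H]1C(C)=CC[C@@H](C/C=C(\C)CO)C1(C)C)C(C)(C)O[Si](CC)(CC)CC | intermediate
43 | CNP0409952.2: all-E (2R,2′S,6′R) C50 carotenoid with 2-prenyl-1-hydroxy acyclic end and 2′-[(2E)-4-hydroxy-3-methylbut-2-enyl] ε-ring end | CC(C)=CC[C@H](/C=C/C(C)=C/C=C/C(C)=C/C=C/C(C)=C/C=C/C=C(C)/C=C/C=C(C)/C=C/[C@@H]1C(C)=CC[C@@H](C/C=C(\C)CO)C1(C)C)C(C)(C)O | target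

**Step count**

Total step count: 28 steps.
Longest linear sequence: 13 steps (steps 10–18, then 25–28).

**Steps most likely to fail**

Step 26 (Proposed new method). What may go wrong: premature formate reduction of the alkenylpalladium iodide, loss of regiocontrol in the carbopalladation, and E/Z isomerisation at C9=C10 through the conjugated C10-palladium intermediate. The fallback sets out from 40 and 14 and comes back at 41. Hydrozirconation of the C9≡C10 alkyne of 40 with Cp2Zr(H)Cl (THF, 0 °C to rt) should place zirconium on the less hindered, methyl-bearing C9 by syn addition and give the (E)-alkenylzirconocene chloride F1. Transmetalation with ZnCl2 gives the alkenylzinc chloride F2, and Negishi coupling of F2 with 14 (Pd(PPh3)4, THF, rt) should give 41 with the same C8–C9 bond and (9E) geometry.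

Step 11. What may go wrong: slow addition of the alkenylrhodium species to a β-carbon that is flanked by the quaternary C1′, and erosion of enantioface selectivity on this hindered dienone. The fallback sets out from 16 and comes back at 19. Copper-catalysed conjugate addition of CH2=CHMgBr (CuI 10 mol %, THF, −40 °C) gives racemic 5-ethenyl-2,4,4-trimethylcyclohex-2-en-1-one F3. The CBS reduction of step 12, used now as a catalyst-controlled reduction of the racemate, should turn the (5S)-enantiomer into 19 and the (5R)-enantiomer into the cis diastereomer (1R,5R)-5-ethenyl-2,4,4-trimethylcyclohex-2-en-1-ol F4. The two diastereomers are separated by chromatography, so C2′ is obtained by resolution instead of by asymmetric catalysis.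

Step 14. What may go wrong: competing [1,2]-shift and protonation of the α-alkoxymethyllithium, because the migration terminus C6′ is flanked by the quaternary C1′. The fallback sets out from 19 and comes back at 23. Johnson–Claisen rearrangement (MeC(OEt)3, cat. EtCO2H, 140 °C) transfers a two-carbon unit suprafacially to C6′ and gives ethyl 2-[(1R,5S)-5-ethenyl-2,6,6-trimethylcyclohex-2-en-1-yl]acetate F5. Saponification (LiOH, THF/H2O) gives 2-[(1R,5S)-5-ethenyl-2,6,6-trimethylcyclohex-2-en-1-yl]acetic acid F6, which is converted (N-hydroxypyridine-2-thione, DCC) into the Barton ester F7. Photolysis of F7 under O2 with t-BuSH (Barton decarboxylative oxygenation) gives [(1R,5S)-5-ethenyl-2,6,6-trimethylcyclohex-2-en-1-yl]methyl hydroperoxide F8, and reduction of F8 with PPh3 gives 23.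

**Further compounds**

F1 | step 26 | (E)-alkenylzirconocene chloride from 40 (Cp2ZrCl on C9, H on C10) | Cl[Zr](C1C=CC=C1)(C1C=CC=C1)/C(C)=C/C=C/C(C)=C/C=C/C=C(C)/C=C/C=C(C)/C=C/[C@@H]1C(C)=CC[C@@H](C/C=C(\C)C(=O)OCC)C1(C)C
F2 | step 26 | (E)-alkenylzinc chloride from F1 (ZnCl on C9) | Cl[Zn]/C(C)=C/C=C/C(C)=C/C=C/C=C(C)/C=C/C=C(C)/C=C/[C@@H]1C(C)=CC[C@@H](C/C=C(\C)C(=O)OCC)C1(C)C
F3 | step 11 | racemic 5-ethenyl-2,4,4-trimethylcyclohex-2-en-1-one | C=CC1CC(=O)C(C)=CC1(C)C
F4 | step 11 | (1R,5R)-5-ethenyl-2,4,4-trimethylcyclohex-2-en-1-ol (cis diastereomer) | C1=C(C)[C@H](O)C[C@H](C=C)C1(C)C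
F5 | step 14 | ethyl 2-[(1R,5S)-5-ethenyl-2,6,6-trimethylcyclohex-2-en-1-yl]acetate | CCOC(=O)C[C@@H]1C(C)=CC[C@@H](C=C)C1(C)C
F6 | step 14 | 2-[(1R,5S)-5-ethenyl-2,6,6-trimethylcyclohex-2-en-1-yl]acetic acid | OC(=O)C[C@@H]1C(C)=CC[C@@H](C=C)C1(C)C
F7 | step 14 | 2-thioxopyridin-1(2H)-yl 2-[(1R,5S)-5-ethenyl-2,6,6-trimethylcyclohex-2-en-1-yl]acetate (Barton ester) | S=c1ccccn1OC(=O)C[C@@H]1C(C)=CC[C@@H](C=C)C1(C)C
F8 | step 14 | [(1R,5S)-5-ethenyl-2,6,6-trimethylcyclohex-2-en-1-yl]methyl hydroperoxide | OOC[C@@H]1C(C)=CC[C@@H](C=C)C1(C)C
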